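**Retrosynthetic overview**
1. The tertiary/primary dibromide is made last, by Br2 addition to an exocyclic methylene. The (Z)-chlorovinyl group comes from a ring ester (reduction, Wittig chloromethylenation).
2. Both ring C–Cl bonds are traced back to the C–O bonds of a cis-1,3-diol, each replaced with inversion. The methylene carbon is added by conjugate reduction/Mannich methylenation.
3. Key step: a catalytic enantioselective, desymmetrising nucleophilic epoxidation (two C–O bonds) of prochiral methyl 1-methyl-4-oxocyclohexa-2,5-diene-1-carboxylate fixes the quaternary centre and the first carbinol.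
4. The dienone comes from benzoic acid by Birch reductive methylation/esterification and oxidation of the doubly allylic CH2.
5. Ring order: the only ring is the six-membered carbocycle, carried over from the benzene ring of benzoic acid. No ring is closed in the route (the oxirane is transient).

Assumption: only benzoic acid and the compounds made from it are numbered; commercial reagents, including those that deliver atoms, are named with SMILES on the reagent lines.

**Step 1**
Reactants: 1 benzoic acid
Product: 3 methyl 1-methylcyclohexa-2,5-diene-1-carboxylate, via lithium carboxylate 2 (not isolated)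
Conditions: Li (3.2 equiv), NH3(l)/THF, −78 °C; MeI (1.5 equiv); NH3 evaporated; DMF, MeI (2 equiv), 23 °C
Reagents that add atoms: iodomethane, CI
Why: Birch reduction of the benzoate gives the 1,4-dihydro enediolate, which is C-methylated at the carboxyl-bearing carbon (Birch reductive alkylation), and the lithium carboxylate is then O-methylated; the product has a mirror plane through C1 and C4, so no stereocentre is set.

**Step 2**
Reactants: 3 methyl 1-methylcyclohexa-2,5-diene-1-carboxylate
Product: 4 methyl 1-methyl-4-oxocyclohexa-2,5-diene-1-carboxylate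
Conditions: Rh2(C6H10NO)4 (dirhodium tetracaprolactamate, 1 mol %), t-BuOOH (70% aq, 5 equiv), K2CO3 (0.5 equiv), CH2Cl2, 23 °C
Reagents that add atoms: tert-butyl hydroperoxide, CC(C)(C)OO
Why: allylic oxidation by tert-butylperoxyl radicals removes the weak doubly allylic C–H and the mixed peroxide collapses to the cross-conjugated dienone; aromatisation cannot compete because C1 is quaternary, and the dienone stays prochiral.

**Step 3**
Reactants: 4 methyl 1-methyl-4-oxocyclohexa-2,5-diene-1-carboxylate
Product: 5 methyl (1S,2R,6S)-2-methyl-5-oxo-7-oxabicyclo[4.1.0]hept-3-ene-2-carboxylate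
Conditions: 9-amino(9-deoxy)epi-quinine (10 mol %), CF3CO2H (20 mol %), 50% aq H2O2 (1.3 equiv), 1,4-dioxane, 35 °C
Reagents that add atoms: hydrogen peroxide, OO
Why: Proposed new method: the primary amine condenses with the dienone carbonyl to a cross-conjugated iminium ion, the protonated quinuclidine holds H2O2 and delivers it to one β-carbon, and the β-peroxy enamine closes to the oxirane (amine-catalysed Weitz–Scheffer epoxidation); because the catalyst has one fixed facial preference at a β-carbon it would attack one enone arm anti and the mirror-image arm syn to the ester, and the steric and dipolar bias of CO2Me against syn attack should leave only the matched arm reactive, so one step sets the quaternary carbon (2R) and both oxirane carbons (1S,6S) with the oxirane anti to the ester, while the remaining enone is mismatched for a second epoxidation; the closest known reaction is the cinchona primary amine salt/H2O2 epoxidation of simple 2-cyclohexenones, which to my knowledge has not been used to desymmetrise a 4-alkyl-4-alkoxycarbonyl cyclohexa-2,5-dienone (which pseudo-enantiomer gives 5 must be confirmed on the first run, the quinidine-derived amine gives the antipode, and any syn-epoxide diastereomer is removed by chromatography).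

**Step 4**
Reactants: 5 methyl (1S,2R,6S)-2-methyl-5-oxo-7-oxabicyclo[4.1.0]hept-3-ene-2-carboxylate
Product: 9 methyl (1S,2R,6S)-2-methyl-4-methylidene-5-oxo-7-oxabicyclo[4.1.0]heptane-2-carboxylate, via lithium enolate 6 (not isolated), via Mannich base 7 (not isolated), via methiodide 8 (not isolated)
Conditions: LiBH(s-Bu)3 (1.1 equiv), THF, −78 °C; Me2N=CH2+ I− (1.5 equiv), −78 → 0 °C; MeI (5 equiv), CH2Cl2, 23 °C; aq NaHCO3
Reagents that add atoms: N,N-dimethylmethylideneammonium iodide (Eschenmoser's salt), C=[N+](C)C.[I-]
Why: the hindered borohydride adds hydride 1,4 to the β-unsubstituted enone (conjugate reduction) to give a regiodefined enolate, which is aminomethylated (Mannich reaction) and, after N-methylation, loses trimethylamine by E1cB to the α-methylene ketone; oxirane and ester are inert at −78 °C and the three stereocentres are untouched (the aminomethyl-bearing carbon is only a transient stereocentre).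

**Step 5**
Reactants: 9 methyl (1S,2R,6S)-2-methyl-4-methylidene-5-oxo-7-oxabicyclo[4.1.0]heptane-2-carboxylate
Product: 11 methyl (1R,2R,4S)-2,4-dihydroxy-1-methyl-5-methylidenecyclohexane-1-carboxylate, via hydroxy enone 10 (not isolated)
Conditions: SmI2 (2.05 equiv, added to 9), THF/MeOH 4:1, −90 °C; then CeCl3·7H2O (1.0 equiv), NaBH4 (1.5 equiv), −78 °C
Reagents that add atoms: none
Why: single-electron reduction of the α,β-epoxy ketone cleaves the Cα–O bond (SmI2 epoxy-ketone opening, faster than reduction of the enone) and leaves the β-carbinol configuration intact, and Luche 1,2-reduction of the exocyclic enone by axial hydride attack on the chair with the hydroxyl equatorial places the new hydroxyl cis to the first (4S), giving the diequatorial cis-1,3-diol.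

**Step 6**
Reactants: 11 methyl (1R,2R,4S)-2,4-dihydroxy-1-methyl-5-methylidenecyclohexane-1-carboxylate
Product: 15 methyl (1S,2S,4S)-2-chloro-4-hydroxy-1-methyl-5-methylidenecyclohexane-1-carboxylate, via silyl ether 12 (not isolated), via triflate 13 (not isolated), via chloro silyl ether 14 (not isolated)
Conditions: Et3SiOTf (1.0 equiv), 2,6-lutidine (4 equiv), CH2Cl2, −78 °C; Tf2O (1.2 equiv), −78 → −20 °C; n-Bu4NCl (3 equiv), −20 → 23 °C; then PPTS (cat.), MeOH, 23 °C
Reagents that add atoms: tetrabutylammonium chloride, CCCC[N+](CCCC)(CCCC)CCCC.[Cl-]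
Why: the unhindered allylic hydroxyl is silylated first, the remaining hydroxyl is triflated and chloride displaces the triflate with inversion (SN2) to set C2–Cl (2S); the cis-1,3 OSiEt3 group holds the triflate equatorial so no anti-periplanar hydrogen is available for E2, and the α-ester suppresses ionisation and 1,2-shifts, the same situation as the 3β-to-3α substitutions of 4,4-dimethyl-3-hydroxy triterpenoids; acidic methanol then removes the silyl group.

**Step 7**
Reactants: 15 methyl (1S,2S,4S)-2-chloro-4-hydroxy-1-methyl-5-methylidenecyclohexane-1-carboxylate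
Product: 17 (1S,4S,5S)-5-chloro-4-[(Z)-2-chloroethenyl]-4-methyl-2-methylidenecyclohexan-1-ol, via aldehyde 16 (not isolated)
Conditions: i-Bu2AlH (2.2 equiv), CH2Cl2, −78 °C; then Ph3P=CHCl [from ClCH2PPh3Cl (3 equiv), NaN(SiMe3)2 (2.9 equiv), THF, −78 °C], −78 → 0 °C; aq KNaC4H4O6
Reagents that add atoms: (chloromethyl)triphenylphosphonium chloride, ClC[P+](c1ccccc1)(c1ccccc1)c1ccccc1.[Cl-]
Why: i-Bu2AlH reduction stops at the aluminium hemiacetal of the α-quaternary ester, which releases the aldehyde to the salt-free chloromethylene ylide (one-pot reduction/Wittig chloro-olefination), a kinetically Z-favoured olefination (about 4:1 Z:E expected, E isomer removed by chromatography); the aldehyde has no α-hydrogen, so the β-chloride cannot eliminate, and no ring stereocentre is touched.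

**Step 8**
Reactants: 17 (1S,4S,5S)-5-chloro-4-[(Z)-2-chloroethenyl]-4-methyl-2-methylidenecyclohexan-1-ol
Product: 18 (1S,2S,4R)-2,4-dichloro-1-[(Z)-2-chloroethenyl]-1-methyl-5-methylidenecyclohexane
Conditions: PPh3 (1.5 equiv), Cl3CC(O)CCl3 (1.5 equiv), CH2Cl2, −20 → 0 °C
Reagents that add atoms: hexachloroacetone, ClC(Cl)(Cl)C(=O)C(Cl)(Cl)Cl
Why: Appel-type chlorination with PPh3/hexachloroacetone converts the allylic alcohol into the chloride by direct SN2 without allylic transposition, so the carbinol is inverted (4R) and the chlorine ends cis to the other ring chlorine and to the chlorovinyl group.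

**Step 9**
Reactants: 18 (1S,2S,4R)-2,4-dichloro-1-[(Z)-2-chloroethenyl]-1-methyl-5-methylidenecyclohexane
Product: 19 (1S,2R,4S,5S)-1-bromo-1-(bromomethyl)-2,4-dichloro-5-[(Z)-2-chloroethenyl]-5-methylcyclohexane
Conditions: Br2 (1.05 equiv), CH2Cl2, −78 °C, dark
Reagents that add atoms: bromine, BrBr
Why: electrophilic anti addition of Br2 occurs only at the electron-rich 1,1-disubstituted exocyclic alkene (the chloroalkene is deactivated); the bromonium ion forms reversibly on the face opposite the axial chlorovinyl group and bromide opens it anti at the tertiary carbon (Markovnikov), giving C–Br on the chlorovinyl face and CH2Br on the methyl face (1S), which is also the more stable epimer because Br is far smaller than CH2Br in the position syn-axial to the chlorovinyl group.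

**Compound list**
1 | benzoic acid | OC(=O)c1ccccc1 | starting material
2 | lithium 1-methylcyclohexa-2,5-diene-1-carboxylate | [Li+].[O-]C(=O)C1(C)C=CCC=C1 | intermediate
3 | methyl 1-methylcyclohexa-2,5-diene-1-carboxylate | COC(=O)C1(C)C=CCC=C1 | intermediate
4 | methyl 1-methyl-4-oxocyclohexa-2,5-diene-1-carboxylate | COC(=O)C1(C)C=CC(=O)C=C1 | intermediate
5 | methyl (1S,2R,6S)-2-methyl-5-oxo-7-oxabicyclo[4.1.0]hept-3-ene-2-carboxylate | C[C@@]1(C(=O)OC)C=CC(=O)[C@H]2O[C@@H]12 | intermediate
6 | lithium (1S,2R,6S)-2-(methoxycarbonyl)-2-methyl-7-oxabicyclo[4.1.0]hept-4-en-5-olate | C[C@@]1(C(=O)OC)CC=C([O-])[C@H]2O[C@@H]12.[Li+] | intermediate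
7 | methyl (1S,2R,6S)-4-[(dimethylamino)methyl]-2-methyl-5-oxo-7-oxabicyclo[4.1.0]heptane-2-carboxylate (both C4 epimers) | C[C@@]1(C(=O)OC)CC(CN(C)C)C(=O)[C@H]2O[C@@H]12 | intermediate
8 | {[(1S,2R,6S)-2-(methoxycarbonyl)-2-methyl-5-oxo-7-oxabicyclo[4.1.0]heptan-4-yl]methyl}trimethylammonium iodide (both C4 epimers) | C[C@@]1(C(=O)OC)CC(C[N+](C)(C)C)C(=O)[C@H]2O[C@@H]12.[I-] | intermediate
9 | methyl (1S,2R,6S)-2-methyl-4-methylidene-5-oxo-7-oxabicyclo[4.1.0]heptane-2-carboxylate | C[C@@]1(C(=O)OC)CC(=C)C(=O)[C@H]2O[C@@H]12 | intermediate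
10 | methyl (1R,2R)-2-hydroxy-1-methyl-5-methylidene-4-oxocyclohexane-1-carboxylate | C[C@@]1(C(=O)OC)CC(=C)C(=O)C[C@H]1O | intermediate
11 | methyl (1R,2R,4S)-2,4-dihydroxy-1-methyl-5-methylidenecyclohexane-1-carboxylate | C[C@@]1(C(=O)OC)CC(=C)[C@@H](O)C[C@H]1O | intermediate
12 | methyl (1R,2R,4S)-2-hydroxy-1-methyl-5-methylidene-4-[(triethylsilyl)oxy]cyclohexane-1-carboxylate | C[C@@]1(C(=O)OC)CC(=C)[C@@H](O[Si](CC)(CC)CC)C[C@H]1O | intermediate
13 | methyl (1R,2R,4S)-1-methyl-5-methylidene-4-[(triethylsilyl)oxy]-2-{[(trifluoromethyl)sulfonyl]oxy}cyclohexane-1-carboxylate | C[C@@]1(C(=O)OC)CC(=C)[C@@H](O[Si](CC)(CC)CC)C[C@H]1OS(=O)(=O)C(F)(F)F | intermediate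
14 | methyl (1S,2S,4S)-2-chloro-1-methyl-5-methylidene-4-[(triethylsilyl)oxy]cyclohexane-1-carboxylate | C[C@@]1(C(=O)OC)CC(=C)[C@@H](O[Si](CC)(CC)CC)C[C@@H]1Cl | intermediate
15 | methyl (1S,2S,4S)-2-chloro-4-hydroxy-1-methyl-5-methylidenecyclohexane-1-carboxylate | C[C@@]1(C(=O)OC)CC(=C)[C@@H](O)C[C@@H]1Cl | intermediate
16 | (1S,2S,4S)-2-chloro-4-hydroxy-1-methyl-5-methylidenecyclohexane-1-carbaldehyde | C[C@@]1(C=O)CC(=C)[C@@H](O)C[C@@H]1Cl | intermediate
17 | (1S,4S,5S)-5-chloro-4-[(Z)-2-chloroethenyl]-4-methyl-2-methylidenecyclohexan-1-ol | C[C@@]1(/C=C\Cl)CC(=C)[C@@H](O)C[C@@H]1Cl | intermediate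
18 | (1S,2S,4R)-2,4-dichloro-1-[(Z)-2-chloroethenyl]-1-methyl-5-methylidenecyclohexane | C[C@@]1(/C=C\Cl)CC(=C)[C@H](Cl)C[C@@H]1Cl | intermediate
19 | (1S,2R,4S,5S)-1-bromo-1-(bromomethyl)-2,4-dichloro-5-[(Z)-2-chloroethenyl]-5-methylcyclohexane | C[C@@]1(/C=C\Cl)C[C@@](Br)(CBr)[C@H](Cl)C[C@@H]1Cl | target

**Total step count:** 9. **Longest linear sequence:** 9 steps (fully linear from benzoic acid).

**Three steps most likely to fail**

Step 3 (the proposed new desymmetrising epoxidation). Risks are poor discrimination between the two enone arms or faces, low ee, and bis-epoxidation. The fallback uses known chemistry, sets out from 4 and comes back at 5. Racemic Weitz–Scheffer epoxidation of 4 (t-BuOOH, DBU, CH2Cl2, 0 °C) gives 5 together with its enantiomer methyl (1R,2S,6R)-2-methyl-5-oxo-7-oxabicyclo[4.1.0]hept-3-ene-2-carboxylate F1. Preparative chiral-phase SFC then delivers 5 as the single enantiomer, and the route continues with step 4.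

Step 6 (backside displacement at the secondary carbon next to the quaternary centre). Risks are no reaction or loss of triflic acid to the ring alkene. The fallback replaces backside attack by front-side chloride delivery on the C2 epimer; it sets out from 11 and comes back at 15. Selective benzoylation of the allylic hydroxyl (BzCl, pyridine, −20 °C) gives methyl (1R,2R,4S)-4-(benzoyloxy)-2-hydroxy-1-methyl-5-methylidenecyclohexane-1-carboxylate F2. Dess–Martin oxidation gives methyl (1R,4S)-4-(benzoyloxy)-1-methyl-5-methylidene-2-oxocyclohexane-1-carboxylate F3. LiBH(s-Bu)3 at −78 °C attacks equatorially and gives the axial, C2-epimeric alcohol methyl (1R,2S,4S)-4-(benzoyloxy)-2-hydroxy-1-methyl-5-methylidenecyclohexane-1-carboxylate F4. SOCl2 converts it into methyl (1R,2S,4S)-4-(benzoyloxy)-2-[(chlorosulfinyl)oxy]-1-methyl-5-methylidenecyclohexane-1-carboxylate F5. With catalytic TiCl4 this collapses with retention (the known stereoretentive chlorination of hindered cyclic alcohols through their chlorosulfites) to methyl (1S,2S,4S)-4-(benzoyloxy)-2-chloro-1-methyl-5-methylidenecyclohexane-1-carboxylate F6. K2CO3 in MeOH removes the benzoate and returns 15.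

Step 9 (facial outcome of the dibromination). The risk is that the required anti opening at the tertiary carbon is syn to the axial chlorovinyl group, so the C1 epimer may predominate. The fallback moves from kinetic to thermodynamic control; it sets out from 18 and comes back at 19. The bromination is run to completion regardless of selectivity, and the unwanted epimer (1R,2R,4S,5S)-1-bromo-1-(bromomethyl)-2,4-dichloro-5-[(Z)-2-chloroethenyl]-5-methylcyclohexane F7 is separated. F7 is then equilibrated with ZnBr2 (10 mol %) in CH2Cl2 at 0 → 23 °C. Reversible ionisation to the bromonium/bromide pair (the 1,2-bromine shift known as mutarotation of vicinal dibromides) funnels F7 into the more stable 19, which has the small bromine rather than CH2Br syn-axial to the chlorovinyl group.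

**Further compounds**
F1 | step 3 | methyl (1R,2S,6R)-2-methyl-5-oxo-7-oxabicyclo[4.1.0]hept-3-ene-2-carboxylate | C[C@]1(C(=O)OC)C=CC(=O)[C@@H]2O[C@H]12
F2 | step 6 | methyl (1R,2R,4S)-4-(benzoyloxy)-2-hydroxy-1-methyl-5-methylidenecyclohexane-1-carboxylate | C[C@@]1(C(=O)OC)CC(=C)[C@@H](OC(=O)c2ccccc2)C[C@H]1O
F3 | step 6 | methyl (1R,4S)-4-(benzoyloxy)-1-methyl-5-methylidene-2-oxocyclohexane-1-carboxylate | C[C@@]1(C(=O)OC)CC(=C)[C@@H](OC(=O)c2ccccc2)CC1=O
F4 | step 6 | methyl (1R,2S,4S)-4-(benzoyloxy)-2-hydroxy-1-methyl-5-methylidenecyclohexane-1-carboxylate | C[C@@]1(C(=O)OC)CC(=C)[C@@H](OC(=O)c2ccccc2)C[C@@H]1O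
F5 | step 6 | methyl (1R,2S,4S)-4-(benzoyloxy)-2-[(chlorosulfinyl)oxy]-1-methyl-5-methylidenecyclohexane-1-carboxylate | C[C@@]1(C(=O)OC)CC(=C)[C@@H](OC(=O)c2ccccc2)C[C@@H]1OS(=O)Cl
F6 | step 6 | methyl (1S,2S,4S)-4-(benzoyloxy)-2-chloro-1-methyl-5-methylidenecyclohexane-1-carboxylate | C[C@@]1(C(=O)OC)CC(=C)[C@@H](OC(=O)c2ccccc2)C[C@@H]1Cl
F7 | step 9 | (1R,2R,4S,5S)-1-bromo-1-(bromomethyl)-2,4-dichloro-5-[(Z)-2-chloroethenyl]-5-methylcyclohexane | C[C@@]1(/C=C\Cl)C[C@](Br)(CBr)[C@H](Cl)C[C@@H]1Cl
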